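**Retrosynthetic overview** (ring A = the dihydrobenzofuran without side chain: O1, C2 = spiro carbon, C3 = CH2, C7a; ring B = the dihydrobenzofuran whose CH, C3′, carries the side chain, ring oxygen O1′; ring C = the benzofuran)
1. The target 26 is the hexabenzyl ether 25 after one global hydrogenolysis.
2. Ring A of 25 is cut at C3–C2 and at O1–C7a, giving benzylic zinc reagent 22 (from fluoroarene 5) and acid chloride 21. Forward: acylation makes the C2 ketone, the B-ring phenoxide closes ring B as a hemiketal, and the hemiketal oxygen closes ring A by displacing fluoride.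
3. Enabling feature: C2 is a ketone-level carbon that can deliver its own oxygen as O1, because O1 sits on C7a, ortho to the C7 isovaleryl ketone (a C7a–F there is SNAr-active), and the B-ring oxygen O1′ is five atoms from C2.
4. 21 comes from Evans alkylation of arylacetyl imide 10 with benzofuranylmethyl bromide 17 (sets C3′). Rings A and B both derive from fluoro ketone 4 (via 5 and 7); ring C from iodophloroglucinol 12 and propargyl alcohol.
5. Ring order: C (step 8), then B and A together (step 14).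

Key step: step 14

Remark: 5-fluororesorcinol (1) and phlorisovalerophenone (11) are taken as commercial; 11 is otherwise one Friedel–Crafts acylation away from phloroglucinol.

**Route**

Step 1
Reactants: 1 5-fluorobenzene-1,3-diol; 2 3-methylbutanoic acid
Product: 3 1-(2-fluoro-4,6-dihydroxyphenyl)-3-methylbutan-1-one
Conditions: BF3·OEt2, 90 °C
Reagents that add atoms: none
Why: Nencki-type Friedel–Crafts C-acylation of a resorcinol goes ortho to one hydroxyl and para to the other (as with orcinol), which places the acyl group next to fluorine.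

Step 2
Reactants: 3
Product: 4 1-[2,4-bis(benzyloxy)-6-fluorophenyl]-3-methylbutan-1-one
Conditions: BnBr, K2CO3, DMF, 60 °C
Reagents that add atoms: benzyl bromide BrCc1ccccc1
Why: Williamson etherification in DMF at 60 °C should alkylate the chelated ortho-hydroxyl as well as the para one.

Step 3
Reactants: 4
Product: 5 1-[4,6-bis(benzyloxy)-3-(chloromethyl)-2-fluorophenyl]-3-methylbutan-1-one
Conditions: MOMCl, ZnCl2 (cat.), CH2Cl2, 0 °C to rt
Reagents that add atoms: chloromethyl methyl ether COCCl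
Why: Blanc chloromethylation (electrophilic aromatic substitution) should go to the position para to one benzyloxy group and ortho to the other, between F and OBn, and not to the position flanked by two ethers.

Step 4
Reactants: 5
Product: 6 [4,6-bis(benzyloxy)-2-fluoro-3-(3-methylbutanoyl)phenyl]acetic acid
Conditions: PdCl2(PPh3)2 (3 mol %), CO (1 atm), K2CO3, THF–H2O, 50 °C; then aq. HCl
Reagents that add atoms: carbon monoxide [C-]#[O+]; water O
Why: Palladium-catalysed hydroxycarbonylation of a benzylic chloride (oxidative addition, CO insertion, hydrolysis of the acyl palladium) gives the arylacetic acid.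

Step 5
Reactants: 6
Product: 7 {4,6-bis(benzyloxy)-3-(3-methylbutanoyl)-2-[2-(trimethylsilyl)ethoxy]phenyl}acetic acid
Conditions: Me3SiCH2CH2OH (excess), KOt-Bu, DMF, 0 to 45 °C; then aq. HCl
Reagents that add atoms: 2-(trimethylsilyl)ethanol C[Si](C)(C)CCO
Why: Nucleophilic aromatic substitution (addition–elimination) of the fluoride activated by the ortho ketone, with the carboxylate keeping the benzylic CH2 from being deprotonated.

Step 6
Reactants: 7; 8 (4S)-4-benzyl-1,3-oxazolidin-2-one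
Product: 10 (4S)-4-benzyl-3-({4,6-bis(benzyloxy)-3-(3-methylbutanoyl)-2-[2-(trimethylsilyl)ethoxy]phenyl}acetyl)-1,3-oxazolidin-2-one, via mixed pivalic anhydride 9 (not isolated)
Conditions: PivCl, Et3N, THF, −20 °C; then 8, LiCl, rt
Reagents that add atoms: none
Why: Evans auxiliary loading by N-acylation with the mixed pivalic anhydride under the LiCl/Et3N protocol needs no strong base.

Step 7
Reactants: 11 3-methyl-1-(2,4,6-trihydroxyphenyl)butan-1-one
Product: 12 1-(2,4,6-trihydroxy-3-iodophenyl)-3-methylbutan-1-one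
Conditions: NIS (1.0 equiv), MeCN, 0 °C
Reagents that add atoms: N-iodosuccinimide O=C1CCC(=O)N1I
Why: Electrophilic aromatic iodination of the phloroglucinol ring, whose two free positions are equivalent, should stop at the mono-iodide with one equivalent of NIS.

Step 8
Reactants: 12; 13 prop-2-yn-1-ol
Product: 15 1-[4,6-dihydroxy-2-(hydroxymethyl)-1-benzofuran-5-yl]-3-methylbutan-1-one, via alkynyl phenol 14 (not isolated)
Conditions: PdCl2(PPh3)2 (3 mol %), CuI (5 mol %), Et3N, DMF, 60 °C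
Reagents that add atoms: none
Why: Sonogashira coupling followed by 5-endo-dig heteroannulation (Larock-type benzofuran synthesis), in which the more acidic, non-chelated para-hydroxyl should close the ring in preference to the ortho-hydroxyl hydrogen-bonded to the ketone.

Step 9
Reactants: 15
Product: 16 1-[4,6-bis(benzyloxy)-2-(hydroxymethyl)-1-benzofuran-5-yl]-3-methylbutan-1-one
Conditions: BnBr, K2CO3, DMF, 70 °C
Reagents that add atoms: benzyl bromide BrCc1ccccc1
Why: Williamson etherification with carbonate alkylates the two phenols and leaves the primary alcohol untouched.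

Step 10
Reactants: 16
Product: 17 1-[4,6-bis(benzyloxy)-2-(bromomethyl)-1-benzofuran-5-yl]-3-methylbutan-1-one
Conditions: CBr4, PPh3, CH2Cl2, 0 °C
Reagents that add atoms: carbon tetrabromide BrC(Br)(Br)Br
Why: Appel bromination converts the furfuryl-type alcohol into the bromide under neutral conditions.

Step 11
Reactants: 10; 17
Product: 19 (4S)-4-benzyl-3-[(2S)-2-{4,6-bis(benzyloxy)-3-(3-methylbutanoyl)-2-[2-(trimethylsilyl)ethoxy]phenyl}-3-[4,6-bis(benzyloxy)-5-(3-methylbutanoyl)-1-benzofuran-2-yl]propanoyl]-1,3-oxazolidin-2-one, via sodium enolate 18 (not isolated)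
Conditions: NaHMDS (1.05 equiv), THF, −78 °C; then 17, −78 to −40 °C
Reagents that add atoms: none
Why: Evans asymmetric alkylation, in which the chelated (Z)-enolate (the doubly activated imide CH2 is deprotonated in preference to the aryl ketones) is alkylated on the face opposite the 4-benzyl group, giving (S) at the new α-aryl centre.

Step 12
Reactants: 19
Product: 20 (2S)-2-{4,6-bis(benzyloxy)-3-(3-methylbutanoyl)-2-[2-(trimethylsilyl)ethoxy]phenyl}-3-[4,6-bis(benzyloxy)-5-(3-methylbutanoyl)-1-benzofuran-2-yl]propanoic acid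
Conditions: LiOH, H2O2, THF–H2O, 0 °C; Na2SO3; then aq. HCl
Reagents that add atoms: hydrogen peroxide OO
Why: Hydroperoxide cleavage of the Evans imide attacks the exocyclic carbonyl and should free the acid without epimerising the α-aryl centre.

Step 13
Reactants: 20
Product: 21 (2S)-2-{4,6-bis(benzyloxy)-3-(3-methylbutanoyl)-2-[2-(trimethylsilyl)ethoxy]phenyl}-3-[4,6-bis(benzyloxy)-5-(3-methylbutanoyl)-1-benzofuran-2-yl]propanoyl chloride
Conditions: 1-chloro-N,N,2-trimethylprop-1-en-1-amine, CH2Cl2, 0 °C to rt; used crude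
Reagents that add atoms: Ghosez reagent (1-chloro-N,N,2-trimethylprop-1-en-1-amine) CC(C)=C(Cl)N(C)C
Why: Acid chloride formation with Ghosez's reagent is neutral (no HCl, no base), so the silylethyl ether, the benzofuran and the α-centre should be left alone.

Step 14
Reactants: 5; 21
Product: 25 hexa-O-benzyl ether of the target (spiro carbon R, C3′ S), via benzylic zinc chloride 22 (not isolated), via fluoro ketone 23 (not isolated), via cesium phenoxide 24 (not isolated)
Conditions: 5, Zn dust, LiCl, THF, 25 °C; then 21, Pd(PPh3)4 (5 mol %), THF, 0 °C to rt; then CsF (6 equiv), DMF, 60 °C, same flask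
Reagents that add atoms: none
Why: Proposed new method: zinc reagent 22 acylates 21 under Pd(0) without base (C3–C2 bond, C3′ untouched); fluoride then removes the 2-(trimethylsilyl)ethyl group, the B-ring phenoxide adds to the new ketone, and the hemiketal alkoxide displaces fluoride at C7a through a Meisenheimer complex stabilised by the ortho C7 ketone (O1–C7a bond), releasing fluoride that carries the chain. The closest known reactions are the Negishi acylation of functionalised benzylic zinc chlorides, the SNAr O-arylation of hemiacetal (anomeric) alkoxides with activated aryl fluorides, and the fluoride-catalysed coupling of silyl-protected phenols with aryl fluorides; their fusion into a spiroketal-forming relay on a hemiketal is not described. Ring B closes by reversible 5-exo-trig hemiketalisation and ring A by irreversible 5-exo addition–elimination. The spiro centre is controlled by C3′: the hemiketal epimer with the bulky ArCH2 arm trans to the C3′ side chain is the more populated and the less hindered in the substitution, which puts O1 cis to the side chain as in the target (R). The step needs the hemiketal oxygen, not the enolate oxygen, to attack and needs retention at C3′; both should follow from the weakly basic medium, in which the phenol is ionised while the ketone is not enolised, and from the phenoxide charge on ring B, which disfavours deprotonation at C3′.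

Step 15
Reactants: 25
Product: 26 1,1'-[(2R,3S)-3-{[4,6-dihydroxy-5-(3-methylbutanoyl)-1-benzofuran-2-yl]methyl}-4,4',6,6'-tetrahydroxy-3H,3'H-2,2'-spirobi[1-benzofuran]-7,7'-diyl]bis(3-methylbutan-1-one)
Conditions: H2 (1 atm), 10 % Pd/C, EtOAc–MeOH, rt
Reagents that add atoms: none
Why: Hydrogenolysis of the six aryl benzyl ethers; the ketal carbon has no benzylic C–O bond, and the chelated aryl ketones and the benzofuran should survive at 1 atm.

**Compound list**

1 | 5-fluorobenzene-1,3-diol | Oc1cc(O)cc(F)c1 | starting material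
2 | 3-methylbutanoic acid | CC(C)CC(=O)O | starting material
3 | 1-(2-fluoro-4,6-dihydroxyphenyl)-3-methylbutan-1-one | CC(C)CC(=O)c1c(F)cc(O)cc1O | intermediate
4 | 1-[2,4-bis(benzyloxy)-6-fluorophenyl]-3-methylbutan-1-one | CC(C)CC(=O)c1c(F)cc(OCc2ccccc2)cc1OCc1ccccc1 | intermediate
5 | 1-[4,6-bis(benzyloxy)-3-(chloromethyl)-2-fluorophenyl]-3-methylbutan-1-one | CC(C)CC(=O)c1c(F)c(CCl)c(OCc2ccccc2)cc1OCc1ccccc1 | intermediate
6 | [4,6-bis(benzyloxy)-2-fluoro-3-(3-methylbutanoyl)phenyl]acetic acid | CC(C)CC(=O)c1c(F)c(CC(=O)O)c(OCc2ccccc2)cc1OCc1ccccc1 | intermediate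
7 | {4,6-bis(benzyloxy)-3-(3-methylbutanoyl)-2-[2-(trimethylsilyl)ethoxy]phenyl}acetic acid | CC(C)CC(=O)c1c(OCC[Si](C)(C)C)c(CC(=O)O)c(OCc2ccccc2)cc1OCc1ccccc1 | intermediate
8 | (4S)-4-benzyl-1,3-oxazolidin-2-one | O=C1N[C@@H](Cc2ccccc2)CO1 | starting material
9 | mixed pivalic anhydride of 7 | CC(C)CC(=O)c1c(OCC[Si](C)(C)C)c(CC(=O)OC(=O)C(C)(C)C)c(OCc2ccccc2)cc1OCc1ccccc1 | intermediate
10 | (4S)-4-benzyl-3-({4,6-bis(benzyloxy)-3-(3-methylbutanoyl)-2-[2-(trimethylsilyl)ethoxy]phenyl}acetyl)-1,3-oxazolidin-2-one | O=C1OC[C@H](Cc2ccccc2)N1C(=O)Cc1c(OCC[Si](C)(C)C)c(C(=O)CC(C)C)c(OCc2ccccc2)cc1OCc1ccccc1 | intermediate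
11 | 3-methyl-1-(2,4,6-trihydroxyphenyl)butan-1-one | CC(C)CC(=O)c1c(O)cc(O)cc1O | starting material
12 | 1-(2,4,6-trihydroxy-3-iodophenyl)-3-methylbutan-1-one | CC(C)CC(=O)c1c(O)cc(O)c(I)c1O | intermediate
13 | prop-2-yn-1-ol | OCC#C | starting material
14 | 1-[2,4,6-trihydroxy-3-(3-hydroxyprop-1-yn-1-yl)phenyl]-3-methylbutan-1-one | CC(C)CC(=O)c1c(O)cc(O)c(C#CCO)c1O | intermediate
15 | 1-[4,6-dihydroxy-2-(hydroxymethyl)-1-benzofuran-5-yl]-3-methylbutan-1-one | CC(C)CC(=O)c1c(O)cc2oc(CO)cc2c1O | intermediate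
16 | 1-[4,6-bis(benzyloxy)-2-(hydroxymethyl)-1-benzofuran-5-yl]-3-methylbutan-1-one | CC(C)CC(=O)c1c(OCc3ccccc3)cc2oc(CO)cc2c1OCc1ccccc1 | intermediate
17 | 1-[4,6-bis(benzyloxy)-2-(bromomethyl)-1-benzofuran-5-yl]-3-methylbutan-1-one | CC(C)CC(=O)c1c(OCc3ccccc3)cc2oc(CBr)cc2c1OCc1ccccc1 | intermediate
18 | sodium (Z)-enolate of imide 10 | [Na+].[O-]/C(=C\c1c(OCC[Si](C)(C)C)c(C(=O)CC(C)C)c(OCc2ccccc2)cc1OCc1ccccc1)N1C(=O)OC[C@@H]1Cc1ccccc1 | intermediate
19 | (4S)-4-benzyl-3-[(2S)-2-{4,6-bis(benzyloxy)-3-(3-methylbutanoyl)-2-[2-(trimethylsilyl)ethoxy]phenyl}-3-[4,6-bis(benzyloxy)-5-(3-methylbutanoyl)-1-benzofuran-2-yl]propanoyl]-1,3-oxazolidin-2-one | O=C1OC[C@H](Cc2ccccc2)N1C(=O)[C@@H](Cc1cc2c(OCc3ccccc3)c(C(=O)CC(C)C)c(OCc3ccccc3)cc2o1)c1c(OCC[Si](C)(C)C)c(C(=O)CC(C)C)c(OCc2ccccc2)cc1OCc1ccccc1 | intermediate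
20 | (2S)-2-{4,6-bis(benzyloxy)-3-(3-methylbutanoyl)-2-[2-(trimethylsilyl)ethoxy]phenyl}-3-[4,6-bis(benzyloxy)-5-(3-methylbutanoyl)-1-benzofuran-2-yl]propanoic acid | OC(=O)[C@@H](Cc1cc2c(OCc3ccccc3)c(C(=O)CC(C)C)c(OCc3ccccc3)cc2o1)c1c(OCC[Si](C)(C)C)c(C(=O)CC(C)C)c(OCc2ccccc2)cc1OCc1ccccc1 | intermediate
21 | (2S)-acid chloride of 20 | ClC(=O)[C@@H](Cc1cc2c(OCc3ccccc3)c(C(=O)CC(C)C)c(OCc3ccccc3)cc2o1)c1c(OCC[Si](C)(C)C)c(C(=O)CC(C)C)c(OCc2ccccc2)cc1OCc1ccccc1 | intermediate
22 | {[4,6-bis(benzyloxy)-2-fluoro-3-(3-methylbutanoyl)phenyl]methyl}zinc chloride | CC(C)CC(=O)c1c(F)c(C[Zn]Cl)c(OCc2ccccc2)cc1OCc1ccccc1 | intermediate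
23 | (3S)-1-[4,6-bis(benzyloxy)-2-fluoro-3-(3-methylbutanoyl)phenyl]-3-{4,6-bis(benzyloxy)-3-(3-methylbutanoyl)-2-[2-(trimethylsilyl)ethoxy]phenyl}-4-[4,6-bis(benzyloxy)-5-(3-methylbutanoyl)-1-benzofuran-2-yl]butan-2-one | CC(C)CC(=O)c1c(F)c(CC(=O)[C@@H](Cc2cc3c(OCc4ccccc4)c(C(=O)CC(C)C)c(OCc4ccccc4)cc3o2)c2c(OCC[Si](C)(C)C)c(C(=O)CC(C)C)c(OCc3ccccc3)cc2OCc2ccccc2)c(OCc2ccccc2)cc1OCc1ccccc1 | intermediate
24 | cesium phenoxide of the keto phenol from 23 (silylethyl group removed) | CC(C)CC(=O)c1c(F)c(CC(=O)[C@@H](Cc2cc3c(OCc4ccccc4)c(C(=O)CC(C)C)c(OCc4ccccc4)cc3o2)c2c([O-])c(C(=O)CC(C)C)c(OCc3ccccc3)cc2OCc2ccccc2)c(OCc2ccccc2)cc1OCc1ccccc1.[Cs+] | intermediate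
25 | hexa-O-benzyl ether of the target (spiro carbon R, C3′ S) | CC(C)CC(=O)c1c(OCc3ccccc3)cc(OCc3ccccc3)c2c1O[C@]1(C2)Oc2c(C(=O)CC(C)C)c(OCc3ccccc3)cc(OCc3ccccc3)c2[C@@H]1Cc1cc2c(OCc3ccccc3)c(C(=O)CC(C)C)c(OCc3ccccc3)cc2o1 | intermediate
26 | 1,1'-[(2R,3S)-3-{[4,6-dihydroxy-5-(3-methylbutanoyl)-1-benzofuran-2-yl]methyl}-4,4',6,6'-tetrahydroxy-3H,3'H-2,2'-spirobi[1-benzofuran]-7,7'-diyl]bis(3-methylbutan-1-one) | CC(C)CC(=O)c1c(O)cc(O)c2c1O[C@]1(C2)Oc2c(C(=O)CC(C)C)c(O)cc(O)c2[C@@H]1Cc1cc2c(O)c(C(=O)CC(C)C)c(O)cc2o1 | target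

**Step count and risks**

Total steps: 15. Longest linear sequence: 11 (steps 1, 2, 3, 4, 5, 6, 11, 12, 13, 14, 15).

Three steps most likely to fail:

1. Step 14 (Proposed new method). What may go wrong: enolisation of the α-aryl ketone before the phenoxide forms, with loss of configuration at C3′; slow fluoride displacement because the doubly flanked C7 ketone is twisted out of conjugation; O-arylation of the enolate instead of the hemiketal, which stops at a benzofuran. Fallback (known chemistry, sets out from 5 and 21, returns at 25): the ring-A oxygen is installed before the fragments are joined and the spiroketal is closed by classical acid-catalysed ketalisation of a dihydroxy ketone. 5 is treated with KOAc in DMF to give benzylic acetate F1. 2-(Trimethylsilyl)ethanol/KOt-Bu then displaces the fluoride and removes the acetyl group to give benzylic alcohol F2, and SOCl2 gives benzylic chloride F3. Its zinc reagent (Zn, LiCl) is acylated with 21 under Pd(PPh3)4 to bis(silylethyl) ketone F4. TBAF buffered with AcOH frees dihydroxy ketone F5, which CSA in CH2Cl2 (4 Å sieves) should close to 25 under thermodynamic control.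

2. Step 5. What may go wrong: enolisation of the activating ketone by the alkoxide, which switches off the substitution; attack of the neighbouring carboxylate on C–F (lactonisation) followed by ring opening to the wrong ether/ester pattern; incomplete substitution at a fluoride flanked on both sides. Fallback (sets out from 11, returns at 7): the oxygen comes from a phenol instead of from a substitution. 11 is benzylated at the para and one ortho oxygen (BnBr 2 equiv, K2CO3, acetone) to dibenzyl ether F6. NIS iodinates ortho to the remaining chelated hydroxyl to give iodophenol F7. Mitsunobu etherification with 2-(trimethylsilyl)ethanol (PPh3, DIAD) gives silylethyl ether F8. Palladium-catalysed Negishi coupling with the Reformatsky reagent BrZnCH2CO2Me (Pd2(dba)3, XPhos) gives methyl arylacetate F9, and LiOH hydrolysis gives 7.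

3. Step 8. What may go wrong: ring closure through the chelated ortho-hydroxyl instead of the para one (wrong annulation regiochemistry), and protodeiodination or oxidative degradation of the polyphenolic iodide under Pd/Cu. Fallback (sets out from 11, returns at 17): the furan oxygen is fixed before the ring is made. 11 is O-propargylated selectively at the most acidic para hydroxyl (propargyl bromide, K2CO3 1 equiv, acetone) to propargyl ether F10. The two ortho hydroxyls are benzylated (BnBr, K2CO3, DMF, 70 °C) to give F11. Aromatic Claisen rearrangement/cyclisation (CsF, N,N-diethylaniline, 190 °C), in which only the former ether oxygen is free to close, gives 2-methylbenzofuran F12. Wohl–Ziegler bromination (NBS, AIBN, PhCF3, 80 °C) of the 2-methyl group gives 17.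

**Further compounds**

F1 | step 14 | [4,6-bis(benzyloxy)-2-fluoro-3-(3-methylbutanoyl)phenyl]methyl acetate | CC(=O)OCc1c(F)c(C(=O)CC(C)C)c(OCc2ccccc2)cc1OCc1ccccc1
F2 | step 14 | 1-{4,6-bis(benzyloxy)-3-(hydroxymethyl)-2-[2-(trimethylsilyl)ethoxy]phenyl}-3-methylbutan-1-one | OCc1c(OCC[Si](C)(C)C)c(C(=O)CC(C)C)c(OCc2ccccc2)cc1OCc1ccccc1
F3 | step 14 | 1-{4,6-bis(benzyloxy)-3-(chloromethyl)-2-[2-(trimethylsilyl)ethoxy]phenyl}-3-methylbutan-1-one | ClCc1c(OCC[Si](C)(C)C)c(C(=O)CC(C)C)c(OCc2ccccc2)cc1OCc1ccccc1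
F4 | step 14 | (3S)-1,3-bis{4,6-bis(benzyloxy)-3-(3-methylbutanoyl)-2-[2-(trimethylsilyl)ethoxy]phenyl}-4-[4,6-bis(benzyloxy)-5-(3-methylbutanoyl)-1-benzofuran-2-yl]butan-2-one | CC(C)CC(=O)c1c(OCC[Si](C)(C)C)c(CC(=O)[C@@H](Cc2cc3c(OCc4ccccc4)c(C(=O)CC(C)C)c(OCc4ccccc4)cc3o2)c2c(OCC[Si](C)(C)C)c(C(=O)CC(C)C)c(OCc3ccccc3)cc2OCc2ccccc2)c(OCc2ccccc2)cc1OCc1ccccc1
F5 | step 14 | (3S)-1,3-bis[4,6-bis(benzyloxy)-2-hydroxy-3-(3-methylbutanoyl)phenyl]-4-[4,6-bis(benzyloxy)-5-(3-methylbutanoyl)-1-benzofuran-2-yl]butan-2-one | CC(C)CC(=O)c1c(O)c(CC(=O)[C@@H](Cc2cc3c(OCc4ccccc4)c(C(=O)CC(C)C)c(OCc4ccccc4)cc3o2)c2c(O)c(C(=O)CC(C)C)c(OCc3ccccc3)cc2OCc2ccccc2)c(OCc2ccccc2)cc1OCc1ccccc1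
F6 | step 5 | 1-[2,4-bis(benzyloxy)-6-hydroxyphenyl]-3-methylbutan-1-one | CC(C)CC(=O)c1c(O)cc(OCc2ccccc2)cc1OCc1ccccc1
F7 | step 5 | 1-[4,6-bis(benzyloxy)-2-hydroxy-3-iodophenyl]-3-methylbutan-1-one | CC(C)CC(=O)c1c(O)c(I)c(OCc2ccccc2)cc1OCc1ccccc1
F8 | step 5 | 1-{4,6-bis(benzyloxy)-3-iodo-2-[2-(trimethylsilyl)ethoxy]phenyl}-3-methylbutan-1-one | CC(C)CC(=O)c1c(OCC[Si](C)(C)C)c(I)c(OCc2ccccc2)cc1OCc1ccccc1
F9 | step 5 | methyl {4,6-bis(benzyloxy)-3-(3-methylbutanoyl)-2-[2-(trimethylsilyl)ethoxy]phenyl}acetate | COC(=O)Cc1c(OCC[Si](C)(C)C)c(C(=O)CC(C)C)c(OCc2ccccc2)cc1OCc1ccccc1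
F10 | step 8 | 1-[2,6-dihydroxy-4-(prop-2-yn-1-yloxy)phenyl]-3-methylbutan-1-one | CC(C)CC(=O)c1c(O)cc(OCC#C)cc1O
F11 | step 8 | 1-[2,6-bis(benzyloxy)-4-(prop-2-yn-1-yloxy)phenyl]-3-methylbutan-1-one | CC(C)CC(=O)c1c(OCc2ccccc2)cc(OCC#C)cc1OCc1ccccc1
F12 | step 8 | 1-[4,6-bis(benzyloxy)-2-methyl-1-benzofuran-5-yl]-3-methylbutan-1-one | CC(C)CC(=O)c1c(OCc3ccccc3)cc2oc(C)cc2c1OCc1ccccc1
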